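Electrophile and target together stay at the charge in the red run, 100% of it at 50.0 min, so each electrophile lost is a target made, and the reckoning below takes each target to set free one acid.

all flasks: electrophile 10 mM

| run | nucleophile | free base | remark | time |
|---|---|---|---|---|
| red | 9 mM | 3 mM | the very flask that is asked about, followed so far |  |
| flask | 9.00 mM | 3.00 mM |  | 4.0 h |

red run (percent of the electrophile charged)

| time / min | electrophile / % | target / % |
|---|---|---|
| 4.00 | 95.0 | 5.2 |
| 6.00 | 91.9 | 7.5 |
| 8.00 | 89.2 | 10.0 |
| 15.0 | 83.1 | 17.8 |
| 20.0 | 77.9 | 21.1 |
| 30.0 | 71.3 | 28.4 |
| 50.0 | 61.8 | 38.4 |

(readings scatter by 0.5 percentage points)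

- the numbers in the tables scatter with a standard deviation of 0.5 percentage points
- the earlier runs do not show how much of nucleophile is bound; that part of a forecast is a guess

- part of the electrophile that has reacted at 4.0 h
- share of the unused nucleophile that is free and not bound as protonated nucleophile, at 4.0 h

On a ladder of times for this flask, the first rung is the taking up of acid, which no reading resolves and which is assumed to be immediate. The next rung is the free base, which can cover acid up to 30.0% of the electrophile, a mark that the target readings pass between 30.0 min and 50.0 min. Then comes the making of target, where 10.0% at 8.00 min reads as a half-life near 55.5 min at the charged amounts, longer than that second rung, while the asked 4.0 h spans 4.32 such half-lives. Past the cover, if acid goes on to the nucleophile, each further target costs two nucleophile, one built in and one protonated, so the flask's nucleophile balance closes at 60.0%. This is the stall conversion: the charges of nucleophile and free base added, divided by 2 times the electrophile charged. The reckoning therefore puts this flask a little short of it at 4.0 h, with a small free share of the unused nucleophile, which is a guess.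

The forecast gives 60% reacted and 18% free, adding that “Binding strength is a guess”. The flask gives 58.0% and 9.48%.

    acid set free + free base ⇌ salt of the base, settled at all times (K = 9.00 × 10⁶ M⁻¹)
    nucleophile + acid set free ⇌ protonated nucleophile, settled at all times (K = 1.40 × 10⁵ M⁻¹)
    electrophile + nucleophile → acid set free + target (k = 93.0 M⁻¹ h⁻¹)
    free base ⇌ dormant form (K = 4.60, k = 0.200 h⁻¹)

The flask stands 2 percentage points below its stall conversion at 4.0 h, holding 2.89 mM of protonated nucleophile, and by 40.0 h it has passed it, at 64.1%, with 0.875 mM of acid set free. The neighbouring flask with 25 mM of electrophile, other charges and the time held, spreads the same nucleophile and free base over more electrophile, so its stall conversion is 24.0%. That neighbour gives 25.0% reacted at 4.0 h, with 1.23% of its unused nucleophile free.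

(The runs stem from a simulated flask for an exercise.)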